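**Retrosynthetic overview**

1. Endgame: the C1 acetate is put on last by an enantiomer-selective (lipase) acetylation of the racemic cis-alcohol 10, which comes from ketone 9 by hydride reduction (ring numbering: C1 C–O, C2 CMe2, C3 CH–CH2OAr, C4 C=CH2, C5, C6; Ar = 2-oxo-2H-chromen-7-yl).
2. Key disconnection: C5–C6 and C2–C3 of ketone 9. This cuts the carbocycle into a C6–C1(=O)–C2 unit (isopropyl methyl ketone) and a C3–C4(=CH2)–C5 unit (the hydroxylated prenyl group of 7-prenyloxycoumarin).
3. Enabling feature: in the six-membered carbocycle the oxygenated carbon C1 and the methylidene-bearing carbon C4 are 1,4-related. The C1 oxygen can therefore be tied as an enol ether to the future C5 (temporary O–C5 bond in allyl vinyl ether 7). A [3,3] shift makes C2–C3 and cuts the tether; the isopropenyl group set free then takes the C6 radical at its CH2 end (C5–C6), and its methyl group becomes the exocyclic CH2.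
4. Ring order: the coumarin bicycle is bought with umbelliferone; the cyclohexane ring is the only ring made, in step 5.
5. Stereochemistry: C3 forms as a racemate in step 5, C1 is set cis to it in step 6, and the (1R,3S) enantiomer is selected in step 7.

Key step: step 5

Assumption: all intermediates up to 10 are achiral or racemic; the single enantiomer is secured only in step 7, which can deliver at most half of the material. Step 5 is run as one flask operation without work-up between its two stages.

**Route**

Step 1
Reactants: 1 umbelliferone (7-hydroxy-2H-chromen-2-one); 2 prenyl bromide (1-bromo-3-methylbut-2-ene)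
Product: 3 7-[(3-methylbut-2-en-1-yl)oxy]-2H-chromen-2-one
Conditions: K2CO3, acetone, reflux
Reagents that add atoms: none
Why: Williamson ether synthesis, in which the acidic phenol of 1 is deprotonated and displaces the primary allylic bromide by SN2, with no stereocenter involved.

Step 2
Reactants: 3 7-[(3-methylbut-2-en-1-yl)oxy]-2H-chromen-2-one
Product: 4 7-{[(2E)-4-hydroxy-3-methylbut-2-en-1-yl]oxy}-2H-chromen-2-one
Conditions: SeO2 (0.5 equiv), t-BuOOH (2 equiv), CH2Cl2, 0 °C to rt
Reagents that add atoms: tert-butyl hydroperoxide, CC(C)(C)OO (terminal oxygen source; the oxygen is relayed by SeO2, O=[Se]=O)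
Why: SeO2 allylic oxidation (ene reaction followed by a [2,3]-sigmatropic shift) should hydroxylate the methyl group trans to the chain of the trisubstituted alkene with E selectivity, and reoxidation by t-BuOOH keeps the reaction largely at the alcohol stage.

Step 3
Reactants: 5 2-bromo-3-methylbut-2-ene
Product: 6 2-iodo-3-methylbut-2-ene
Conditions: CuI (5 mol %), trans-N,N′-dimethylcyclohexane-1,2-diamine (10 mol %), NaI (2 equiv), 1,4-dioxane, 110 °C (sealed)
Reagents that add atoms: sodium iodide, [Na+].[I-]
Why: copper-catalysed halogen exchange (vinylic Finkelstein reaction) should convert the alkenyl bromide into the more reactive iodide, driven by excess NaI and precipitation of NaBr.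

Step 4
Reactants: 4 7-{[(2E)-4-hydroxy-3-methylbut-2-en-1-yl]oxy}-2H-chromen-2-one; 6 2-iodo-3-methylbut-2-ene (2 equiv)
Product: 7 7-({(2E)-3-methyl-4-[(3-methylbut-2-en-2-yl)oxy]but-2-en-1-yl}oxy)-2H-chromen-2-one
Conditions: CuI (10 mol %), 3,4,7,8-tetramethyl-1,10-phenanthroline (20 mol %), Cs2CO3 (1.5 equiv), toluene, 80 °C; chromatography on base-washed silica
Reagents that add atoms: none
Why: Ullmann-type copper-catalysed C–O coupling of a primary allylic alcohol with an alkenyl iodide should give the regiodefined tetrasubstituted enol ether, and at 80 °C the [3,3] shift of this ether should still be slow enough for it to be isolated.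

Step 5
Reactants: 7 7-({(2E)-3-methyl-4-[(3-methylbut-2-en-2-yl)oxy]but-2-en-1-yl}oxy)-2H-chromen-2-one
Product: 9 rac-2,2-dimethyl-4-methylidene-3-{[(2-oxo-2H-chromen-7-yl)oxy]methyl}cyclohexan-1-one, via methyl ketone 8 (not isolated)
Conditions: PhCl, 135 °C (sealed tube); then, in the same flask, AcOH, Mn(OAc)3·2H2O (slightly more than 2 equiv), Cu(OAc)2·H2O (1 equiv), 80 °C
Reagents that add atoms: none
Why: Heating 7 triggers a Claisen ([3,3]-sigmatropic) rearrangement through a chair transition state in which the enol-ether carbon (future C2) can only bond to the distal allyl carbon (future C3), so the congested C2–C3 bond forms with full regiocontrol while the temporary O–C5 bond breaks, giving methyl ketone 8 with an isopropenyl group; Mn(OAc)3 then forms the trivalent-manganese enolate on the only enolisable side (the methyl group, C6), the resulting α-keto radical adds to the CH2 end of the 1,1-disubstituted alkene (C5–C6), and Cu(OAc)2 oxidises the tertiary C4 radical by β-hydride loss from the methyl group to the exocyclic alkene. The closest known reaction types are the thermal rearrangement of ketone-derived allyl vinyl ethers to α-quaternary ketones and the Mn(OAc)3/Cu(OAc)2 oxidative free-radical cyclisation of unsaturated ketones. The single ring is closed in the 6-endo-trig radical mode, which should win over 5-exo because the attacked carbon is unsubstituted, the radical formed is tertiary and the carbonyl group lies inside the forming ring. The new stereocenter C3 is created in the sigmatropic stage from an achiral substrate and is therefore racemic; there is no diastereomer issue because C2 carries two methyl groups, and the (3S) series is selected in step 7. The step needs bond formation at C3 rather than at the CH2 terminus (secured by the O-tether), enolisation toward C6 only (C2 is quaternary), the exocyclic rather than an endocyclic alkene (divalent copper removes the least hindered β-hydrogen) and no further oxidation of 9 at C6 (limited oxidant, reaction stopped before full conversion, 8 recovered).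

Step 6
Reactants: 9 rac-2,2-dimethyl-4-methylidene-3-{[(2-oxo-2H-chromen-7-yl)oxy]methyl}cyclohexan-1-one
Product: 10 rac-(1R*,3S*)-2,2-dimethyl-4-methylidene-3-{[(2-oxo-2H-chromen-7-yl)oxy]methyl}cyclohexan-1-ol (cis)
Conditions: NaBH4, CeCl3·7H2O, MeOH/CH2Cl2, −40 °C
Reagents that add atoms: none
Why: Luche-type hydride reduction, in which hydride should reach the carbonyl carbon from the face away from the C3 CH2OAr group (axial attack on the conformer with that group equatorial, equatorial attack on the conformer with it axial), so that OH and CH2OAr end up cis, while the coumarin lactone should survive NaBH4 at low temperature.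

Step 7
Reactants: 10 rac-(1R*,3S*)-2,2-dimethyl-4-methylidene-3-{[(2-oxo-2H-chromen-7-yl)oxy]methyl}cyclohexan-1-ol
Product: 11 (1R,3S)-2,2-dimethyl-4-methylidene-3-{[(2-oxo-2H-chromen-7-yl)oxy]methyl}cyclohexyl acetate (target)
Conditions: immobilised lipase from Burkholderia cepacia, vinyl acetate (3 equiv), t-BuOMe, 35 °C, stopped near half conversion
Reagents that add atoms: vinyl acetate, C=COC(C)=O
Why: lipase-catalysed irreversible transesterification (kinetic resolution), in which the enzyme is expected to acylate the secondary alcohol with R configuration at the carbinol carbon (large group the quaternary C2, medium group the C6 methylene), which in the cis racemate is the (1R,3S) enantiomer, so the acetate formed should be the target and the (1S,3R) alcohol should remain.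

**Compound list**

1 | umbelliferone (7-hydroxy-2H-chromen-2-one) | Oc1ccc2ccc(=O)oc2c1 | starting material
2 | prenyl bromide (1-bromo-3-methylbut-2-ene) | CC(C)=CCBr | starting material
3 | 7-[(3-methylbut-2-en-1-yl)oxy]-2H-chromen-2-one | CC(C)=CCOc1ccc2ccc(=O)oc2c1 | intermediate
4 | 7-{[(2E)-4-hydroxy-3-methylbut-2-en-1-yl]oxy}-2H-chromen-2-one | C/C(CO)=C\COc1ccc2ccc(=O)oc2c1 | intermediate
5 | 2-bromo-3-methylbut-2-ene | CC(C)=C(C)Br | starting material
6 | 2-iodo-3-methylbut-2-ene | CC(C)=C(C)I | intermediate
7 | 7-({(2E)-3-methyl-4-[(3-methylbut-2-en-2-yl)oxy]but-2-en-1-yl}oxy)-2H-chromen-2-one | C/C(COC(C)=C(C)C)=C\COc1ccc2ccc(=O)oc2c1 | intermediate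
8 | rac-7-{[3,3-dimethyl-4-oxo-2-(prop-1-en-2-yl)pentyl]oxy}-2H-chromen-2-one (racemate, not isolated) | CC(=O)C(C)(C)C(COc1ccc2ccc(=O)oc2c1)C(C)=C | intermediate
9 | rac-2,2-dimethyl-4-methylidene-3-{[(2-oxo-2H-chromen-7-yl)oxy]methyl}cyclohexan-1-one (racemate) | C=C1CCC(=O)C(C)(C)C1COc1ccc2ccc(=O)oc2c1 | intermediate
10 | rac-(1R*,3S*)-2,2-dimethyl-4-methylidene-3-{[(2-oxo-2H-chromen-7-yl)oxy]methyl}cyclohexan-1-ol (cis racemate, both enantiomers written) | C=C1CC[C@@H](O)C(C)(C)[C@H]1COc1ccc2ccc(=O)oc2c1.C=C1CC[C@H](O)C(C)(C)[C@@H]1COc1ccc2ccc(=O)oc2c1 | intermediate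
11 | (1R,3S)-2,2-dimethyl-4-methylidene-3-{[(2-oxo-2H-chromen-7-yl)oxy]methyl}cyclohexyl acetate | C=C1CC[C@@H](OC(C)=O)C(C)(C)[C@H]1COc1ccc2ccc(=O)oc2c1 | target

**Step count and risks**

Total: 7 steps. Longest linear sequence: 6 steps (1, 2, 4, 5, 6, 7); step 3 prepares the coupling partner.

Steps most likely to fail:

Step 5. The oxidative stage may suffer from further oxidation of the product ketone at C6, from non-selective β-hydride loss giving endocyclic alkene isomers, and from slow enolisation of the hindered methyl ketone. The fallback sets out from 7 and returns at 9. Only the thermal rearrangement is run (PhCl, 135 °C) and methyl ketone 8 is isolated. Ene-type allylic chlorination of its isopropenyl group (N-chlorosuccinimide, catalytic PhSeCl, CH2Cl2, rt) should move the double bond into the former methyl group and give the allylic chloride 7-{[2-(3-chloroprop-1-en-2-yl)-3,3-dimethyl-4-oxopentyl]oxy}-2H-chromen-2-one F1. LiN(SiMe3)2 (THF, −78 to 0 °C) then forms the only possible enolate, which should close the six-membered ring by intramolecular C-alkylation; both CH2 ends of the 2-substituted allyl chloride lead to the same ketone 9. No oxidant is involved and the exocyclic alkene is fixed by constitution.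

Step 7. The hindered alcohol next to the quaternary carbon may be acylated too slowly, or the enzyme may discriminate the enantiomers poorly. The fallback sets out from 10 and returns at 11. Racemic 10 is esterified with (S)-2-methoxy-2-phenylacetic acid (DCC, DMAP, CH2Cl2). The two diastereomeric esters, (1R,3S)-2,2-dimethyl-4-methylidene-3-{[(2-oxo-2H-chromen-7-yl)oxy]methyl}cyclohexyl (2S)-2-methoxy-2-phenylacetate F2 and its (1S,3R) diastereomer F3, are separated by chromatography. Methanolysis of F2 (K2CO3, MeOH, 0 °C to rt, then mild acidification to reclose any opened lactone) gives the single-enantiomer alcohol (1R,3S)-2,2-dimethyl-4-methylidene-3-{[(2-oxo-2H-chromen-7-yl)oxy]methyl}cyclohexan-1-ol F4, and Ac2O/pyridine/DMAP gives 11.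

Step 4. The tetrasubstituted alkenyl iodide may couple sluggishly, the caesium alkoxide may open the coumarin lactone, and the enol ether may hydrolyse or rearrange during isolation. The fallback sets out from 4 and returns at 9 through 8. Alcohol 4 is heated with 2,2-dimethoxy-3-methylbutane and catalytic propanoic acid in xylene at 135 °C with removal of methanol (ketal Claisen rearrangement). Alcohol exchange gives the mixed ketal 7-{[(2E)-4-[(2-methoxy-3-methylbutan-2-yl)oxy]-3-methylbut-2-en-1-yl]oxy}-2H-chromen-2-one F5, loss of methanol gives enol ether 7 in the flask, and this rearranges directly to ketone 8. Ketone 8 is isolated and cyclised to 9 in a separate flask under the Mn(OAc)3/Cu(OAc)2 conditions of step 5. The enol ether has to form toward the isopropyl carbon (the more substituted side); any regioisomeric ketone from the methyl side is removed by chromatography.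

**Further compounds**

F1 | step 5 | 7-{[2-(3-chloroprop-1-en-2-yl)-3,3-dimethyl-4-oxopentyl]oxy}-2H-chromen-2-one (racemate) | CC(=O)C(C)(C)C(COc1ccc2ccc(=O)oc2c1)C(=C)CCl
F2 | step 7 | (1R,3S)-2,2-dimethyl-4-methylidene-3-{[(2-oxo-2H-chromen-7-yl)oxy]methyl}cyclohexyl (2S)-2-methoxy-2-phenylacetate | C=C1CC[C@@H](OC(=O)[C@@H](OC)c3ccccc3)C(C)(C)[C@H]1COc1ccc2ccc(=O)oc2c1
F3 | step 7 | (1S,3R)-2,2-dimethyl-4-methylidene-3-{[(2-oxo-2H-chromen-7-yl)oxy]methyl}cyclohexyl (2S)-2-methoxy-2-phenylacetate | C=C1CC[C@H](OC(=O)[C@@H](OC)c3ccccc3)C(C)(C)[C@@H]1COc1ccc2ccc(=O)oc2c1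
F4 | step 7 | (1R,3S)-2,2-dimethyl-4-methylidene-3-{[(2-oxo-2H-chromen-7-yl)oxy]methyl}cyclohexan-1-ol | C=C1CC[C@@H](O)C(C)(C)[C@H]1COc1ccc2ccc(=O)oc2c1
F5 | step 4 | 7-{[(2E)-4-[(2-methoxy-3-methylbutan-2-yl)oxy]-3-methylbut-2-en-1-yl]oxy}-2H-chromen-2-one | C/C(COC(C)(OC)C(C)C)=C\COc1ccc2ccc(=O)oc2c1
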